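**Retrosynthetic overview**

1. Target ⇒ 15‑O‑silyl 2,3‑cis‑diol ⇒ C3 ketone (hydroxylation of the C2 enolate, then hydride reduction). The C7=C8–C17 unit ⇒ C8 ketone (C7 enol triflate, iron‑catalysed methylation).
2. Key disconnection at C10–C20 and C9–C11: cis‑fused C8 ketone ⇒ bicyclic C8(=O)–C9=C10 enone + Me2CuLi + (E)‑homoallylic iodide. It rests on this feature (labdane numbering; ring A = C1–C5 and C10, ring B = C5–C10): the angular methyl C20 on C10 is cis to H‑5 and to the C9 chain, and C10 and C9 are the β‑ and α‑carbons of a C8 carbonyl.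
3. Enone ⇒ 6‑methoxy‑2‑tetralone: C4 gem‑dimethyl by benzylic dialkylation, C3 by CBS reduction, C5 by Birch reduction/hydrolysis/conjugation. Iodide ⇒ but‑3‑yn‑1‑ol by carboalumination.
4. Ring order: no ring is formed in the route. Ring A is the saturated ring of the tetralone; ring B is its anisole ring, unmasked by Birch reduction.
5. Stereochemical relay: catalyst → C3 → C5 → C10 and C9 (key step) → C2 → C3 (re‑set after oxidation).

Key step: step 11

Remark on the chemistry: labdane names below denote the carbon skeleton only, with every configuration given by explicit CIP descriptors. "α face" is the face that carries C20, H‑5 and the C9 chain in the target; "β face" is the face of the two hydroxyls.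

**Route**

Step 1
Reactants: 1 6‑methoxy‑2‑tetralone; 2 iodomethane
Product: 4 6‑methoxy‑1,1‑dimethyl‑3,4‑dihydronaphthalen‑2(1H)‑one, via 6‑methoxy‑1‑methyl‑2‑tetralone 3 (not isolated)
Conditions: KOt‑Bu (2.2 equiv), THF, 0 °C; MeI (2.5 equiv), 0 °C → rt
Reagents that add atoms: iodomethane (second equivalent), CI
Why: Enolate C‑alkylation: a 2‑tetralone enolises toward the benzylic C1, so two successive methylations, each consuming one equivalent of iodomethane, place the gem‑dimethyl group there (labdane C4), and limiting base and MeI keeps methylation at C3 low.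

Step 2
Reactants: 4 6‑methoxy‑1,1‑dimethyl‑3,4‑dihydronaphthalen‑2(1H)‑one
Product: 5 (S)‑6‑methoxy‑1,1‑dimethyl‑1,2,3,4‑tetrahydronaphthalen‑2‑ol
Conditions: (R)‑2‑methyl‑CBS‑oxazaborolidine (0.1 equiv), BH3·SMe2, THF, −20 °C; MeOH, then aq. NH4Cl
Reagents that add atoms: none
Why: Corey–Bakshi–Shibata reduction in which the quaternary benzylic carbon acts as the large and the ring CH2 as the small substituent, so the (R)‑catalyst should deliver hydride to the face that gives the (S)‑carbinol (labdane C3).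

Step 3
Reactants: 5 (S)‑6‑methoxy‑1,1‑dimethyl‑1,2,3,4‑tetrahydronaphthalen‑2‑ol
Product: 6 (S)‑6‑methoxy‑1,1‑dimethyl‑1,2,3,4,5,8‑hexahydronaphthalen‑2‑ol
Conditions: Li, NH3(l), THF, t‑BuOH, −78 → −33 °C; NH4Cl
Reagents that add atoms: none
Why: Birch reduction of the anisole ring keeps the methoxy‑bearing carbon and the two ring‑fusion carbons sp2 and protonates C5 and C8, the known outcome for 6‑methoxytetralins, while the lithium alkoxide of the carbinol is inert.

Step 4
Reactants: 6 (S)‑6‑methoxy‑1,1‑dimethyl‑1,2,3,4,5,8‑hexahydronaphthalen‑2‑ol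
Product: 8 (4aR,6S)‑6‑hydroxy‑5,5‑dimethyl‑4,4a,5,6,7,8‑hexahydronaphthalen‑2(3H)‑one, via deconjugated enone 7 (not isolated)
Conditions: 2 M aq. HCl, THF/MeOH, rt → 45 °C
Reagents that add atoms: water, O
Why: Acid hydrolysis of the enol ether gives the β,γ‑unsaturated ketone, which isomerises through its dienol to the conjugated enone; γ‑protonation creates C5, and under these equilibrating conditions the epimer with the C3 hydroxyl and C6 both equatorial on ring A (H‑5 trans to the hydroxyl) should predominate, though only modestly, so the minor C5 epimer is separated by chromatography and returned to the same acid.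

Step 5
Reactants: 8 (4aR,6S)‑6‑hydroxy‑5,5‑dimethyl‑4,4a,5,6,7,8‑hexahydronaphthalen‑2(3H)‑one
Product: 9 (4aR,6S)‑5,5‑dimethyl‑6‑(triethylsilyloxy)‑4,4a,5,6,7,8‑hexahydronaphthalen‑2(3H)‑one
Conditions: TESCl, imidazole, DMAP (cat.), DMF, rt
Reagents that add atoms: chlorotriethylsilane, CC[Si](Cl)(CC)CC
Why: Silylation of the equatorial secondary alcohol; the triethylsilyl ether is chosen because it survives organometallic and amide bases yet is cleaved by mild acid in the presence of a primary tert‑butyldiphenylsilyl ether, which a tert‑butyldimethylsilyl ether at this hindered position would not allow.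

Step 6
Reactants: 10 but‑3‑yn‑1‑ol
Product: 11 (but‑3‑yn‑1‑yloxy)(tert‑butyl)dimethylsilane
Conditions: TBSCl, imidazole, CH2Cl2, rt
Reagents that add atoms: tert‑butyldimethylsilyl chloride, CC(C)(C)[Si](C)(C)Cl
Why: Standard silylation of a primary alcohol, which masks the hydroxyl for the carboalumination.

Step 7
Reactants: 11 (but‑3‑yn‑1‑yloxy)(tert‑butyl)dimethylsilane
Product: 14 (E)‑5‑(tert‑butyldimethylsilyloxy)‑3‑methylpent‑2‑en‑1‑ol, via alkenyldimethylalane 12 (not isolated), via lithium alkenylalanate 13 (not isolated)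
Conditions: Me3Al, Cp2ZrCl2 (0.2 equiv), CH2Cl2, 0 °C → rt; n‑BuLi, hexane/THF, −78 °C; (CH2O)n, THF, −78 °C → rt; aq. HCl
Reagents that add atoms: trimethylaluminium, C[Al](C)C; paraformaldehyde (formaldehyde unit), C=O
Why: Zirconium‑catalysed Negishi carboalumination adds methyl and aluminium syn across the terminal alkyne with methyl on the internal carbon, and the alanate formed with n‑BuLi is hydroxymethylated by formaldehyde with retention, which fixes the E trisubstituted alkene.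

Step 8
Reactants: 14 (E)‑5‑(tert‑butyldimethylsilyloxy)‑3‑methylpent‑2‑en‑1‑ol
Product: 15 (E)‑1‑(tert‑butyldiphenylsilyloxy)‑5‑(tert‑butyldimethylsilyloxy)‑3‑methylpent‑2‑ene
Conditions: TBDPSCl, imidazole, CH2Cl2, rt
Reagents that add atoms: tert‑butyldiphenylsilyl chloride, CC(C)(C)[Si](Cl)(c1ccccc1)c1ccccc1
Why: Standard silylation of the primary allylic alcohol with the more acid‑stable silyl group.

Step 9
Reactants: 15 (E)‑1‑(tert‑butyldiphenylsilyloxy)‑5‑(tert‑butyldimethylsilyloxy)‑3‑methylpent‑2‑ene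
Product: 16 (E)‑5‑(tert‑butyldiphenylsilyloxy)‑3‑methylpent‑3‑en‑1‑ol
Conditions: PPTS, EtOH, 45 °C
Reagents that add atoms: none
Why: Acid‑catalysed solvolysis cleaves a primary tert‑butyldimethylsilyl ether far faster than a primary tert‑butyldiphenylsilyl ether, so only the homoallylic hydroxyl is released.

Step 10
Reactants: 16 (E)‑5‑(tert‑butyldiphenylsilyloxy)‑3‑methylpent‑3‑en‑1‑ol
Product: 17 (E)‑tert‑butyl[(5‑iodo‑3‑methylpent‑2‑en‑1‑yl)oxy]diphenylsilane
Conditions: PPh3, I2, imidazole, CH2Cl2, 0 °C → rt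
Reagents that add atoms: iodine, II
Why: Appel‑type iodination: the alkoxyphosphonium salt of the primary alcohol is displaced by iodide in an SN2 step that leaves the alkene geometry untouched.

Step 11
Reactants: 9 (4aR,6S)‑5,5‑dimethyl‑6‑(triethylsilyloxy)‑4,4a,5,6,7,8‑hexahydronaphthalen‑2(3H)‑one; 17 (E)‑tert‑butyl[(5‑iodo‑3‑methylpent‑2‑en‑1‑yl)oxy]diphenylsilane; 18 methyllithium
Product: 22 (3S,5R,9S,10R,13E)‑15‑(tert‑butyldiphenylsilyloxy)‑3‑(triethylsilyloxy)‑17‑norlabd‑13‑en‑8‑one, via lithium dimethylcuprate 19 (not isolated), via trimethylsilyl enol ether 20 (not isolated), via lithium enolate 21 (not isolated)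
Conditions: CuI, MeLi (2 equiv per Cu), THF, −30 °C; TMSCl, 9, −78 → −30 °C; Et3N, pentane, filtration under Ar, concentration; MeLi (1.1 equiv), THF, 0 °C; HMPA, 17 (2 equiv), −78 → 0 °C; aq. NH4Cl
Reagents that add atoms: none
Why: Me2CuLi, activated by TMSCl, transfers methyl to the β‑carbon C10 of the C8(=O)–C9=C10 enone and the enolate is trapped as the C8–C9 silyl enol ether; once the copper salts are filtered off, MeLi cleaves the O–Si bond to the regiodefined lithium enolate, which is alkylated at C9 by the primary iodide (SN2) in one telescoped operation. The closest known reaction type is cuprate conjugate addition to octalones, which gives cis‑fused angular‑methyl decalones, followed by alkylation of the regenerated enolate; no ring is closed. C10 is controlled by C5 and the C4 gem‑dimethyl group: ring A keeps the chair with H‑5 axial and the C3 silyloxy group equatorial, so the C4 β‑methyl is axial and 1,3‑diaxial to the β trajectory at C10, and the methyl enters on the α face, cis to H‑5. C9 is controlled by the cis fusion just formed: C4 is axial on ring B and its β‑methyl lies over the β face of C9, so the iodide should approach the α face and place the chain cis to C20 and H‑5, equatorial on ring B, which should also be the more stable C9 epimer. The step needs C‑ over O‑alkylation, substitution over E2 of the homoallylic iodide (its β‑hydrogens are allylic) and mono‑ over polyalkylation; these are addressed by the lithium counter‑ion with HMPA, low temperature, excess iodide and the absence of a proton source, so the enolate cannot migrate to the C7 side.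

Step 12
Reactants: 22 (3S,5R,9S,10R,13E)‑15‑(tert‑butyldiphenylsilyloxy)‑3‑(triethylsilyloxy)‑17‑norlabd‑13‑en‑8‑one
Product: 24 (3S,5R,9S,10R,13E)‑15‑(tert‑butyldiphenylsilyloxy)‑3‑(triethylsilyloxy)‑17‑norlabda‑7,13‑dien‑8‑yl trifluoromethanesulfonate, via potassium enolate 23 (not isolated)
Conditions: KN(SiMe3)2, THF, −78 °C; PhNTf2, −78 → 0 °C; aq. NH4Cl
Reagents that add atoms: N‑phenylbis(trifluoromethanesulfonimide), O=S(=O)(N(c1ccccc1)S(=O)(=O)C(F)(F)F)C(F)(F)F
Why: Kinetic deprotonation removes a proton from the open C7 methylene and not from the tertiary C9–H beside the quaternary C10, and the potassium enolate is O‑sulfonylated (enol triflate formation), which leaves the C9 centre untouched.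

Step 13
Reactants: 24 (3S,5R,9S,10R,13E)‑15‑(tert‑butyldiphenylsilyloxy)‑3‑(triethylsilyloxy)‑17‑norlabda‑7,13‑dien‑8‑yl trifluoromethanesulfonate
Product: 25 (3S,5R,9R,10S,13E)‑15‑(tert‑butyldiphenylsilyloxy)‑3‑(triethylsilyloxy)labda‑7,13‑diene
Conditions: Fe(acac)3 (10 mol%), MeMgBr, THF/NMP, −30 → 0 °C
Reagents that add atoms: methylmagnesium bromide, C[Mg]Br
Why: Iron‑catalysed Kumada‑type cross‑coupling of an alkenyl triflate with a methyl Grignard reagent puts C17 on C8 without moving the C7=C8 double bond, and silyl ethers and the remote alkene are inert at this temperature.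

Step 14
Reactants: 25 (3S,5R,9R,10S,13E)‑15‑(tert‑butyldiphenylsilyloxy)‑3‑(triethylsilyloxy)labda‑7,13‑diene
Product: 26 (3S,5R,9R,10S,13E)‑15‑(tert‑butyldiphenylsilyloxy)labda‑7,13‑dien‑3‑ol
Conditions: PPTS, MeOH/CH2Cl2, rt
Reagents that add atoms: none
Why: Acid‑catalysed methanolysis removes a triethylsilyl ether several orders of magnitude faster than a primary tert‑butyldiphenylsilyl ether, so only the C3 hydroxyl is released.

Step 15
Reactants: 26 (3S,5R,9R,10S,13E)‑15‑(tert‑butyldiphenylsilyloxy)labda‑7,13‑dien‑3‑ol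
Product: 27 (5R,9R,10S,13E)‑15‑(tert‑butyldiphenylsilyloxy)labda‑7,13‑dien‑3‑one
Conditions: Dess–Martin periodinane, CH2Cl2, rt
Reagents that add atoms: none
Why: Dess–Martin oxidation converts the secondary alcohol into the ketone under near‑neutral conditions that leave both trisubstituted alkenes and the allylic silyl ether alone; the C3 centre has by now passed its information on to C5, C10 and C9.

Step 16
Reactants: 27 (5R,9R,10S,13E)‑15‑(tert‑butyldiphenylsilyloxy)labda‑7,13‑dien‑3‑one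
Product: 29 (2S,5R,9R,10S,13E)‑15‑(tert‑butyldiphenylsilyloxy)‑2‑hydroxylabda‑7,13‑dien‑3‑one, via potassium enolate 28 (not isolated)
Conditions: KN(SiMe3)2, THF, −78 °C; (±)‑trans‑2‑(phenylsulfonyl)‑3‑phenyloxaziridine, −78 °C; aq. NH4Cl
Reagents that add atoms: trans‑2‑(phenylsulfonyl)‑3‑phenyloxaziridine, O=S(=O)(c1ccccc1)N1OC1c1ccccc1
Why: Davis enolate hydroxylation, chosen because the sulfonyloxaziridine does not epoxidise the two trisubstituted alkenes: the ketone can enolise only toward C2 (C4 is quaternary), and without the equatorial C3 silyloxy anchor ring A should prefer the half‑chair with C20 and the C4 α‑methyl axial on the α face (the other one puts C4 axial on ring B and forces A(1,2) strain between C17 and C11), so the oxidant should attack C2 from the β face and give the equatorial 2β‑hydroxy ketone.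

Step 17
Reactants: 29 (2S,5R,9R,10S,13E)‑15‑(tert‑butyldiphenylsilyloxy)‑2‑hydroxylabda‑7,13‑dien‑3‑one
Product: 30 (2S,3R,5R,9R,10S,13E)‑15‑(tert‑butyldiphenylsilyloxy)labda‑7,13‑diene‑2,3‑diol
Conditions: LiBH(s‑Bu)3 (3 equiv), THF, −78 °C; aq. NaOH/H2O2, 0 °C
Reagents that add atoms: none
Why: Bulky‑hydride reduction of a cyclohexanone: the equatorial 2β‑oxygen holds ring A in the chair in which C6 is axial and blocks the axial (β) trajectory at C3, so hydride should enter equatorially from the α face and give the axial 3β‑alcohol, cis to the 2β‑hydroxyl.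

Step 18
Reactants: 30 (2S,3R,5R,9R,10S,13E)‑15‑(tert‑butyldiphenylsilyloxy)labda‑7,13‑diene‑2,3‑diol
Product: 31 (2S,3R,5R,9R,10S,13E)‑labda‑7,13‑diene‑2,3,15‑triol
Conditions: TBAF, THF, 0 °C → rt; aq. NH4Cl
Reagents that add atoms: none
Why: Fluoride‑mediated cleavage of the silyl ether, driven by Si–F bond formation, with no other fluoride‑sensitive group in the molecule.

Step 19
Reactants: 31 (2S,3R,5R,9R,10S,13E)‑labda‑7,13‑diene‑2,3,15‑triol
Product: 32 (2S,3R,5R,9R,10S,13E)‑2,3‑dihydroxylabda‑7,13‑dien‑15‑yl acetate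
Conditions: AcCl (1.05 equiv), 2,4,6‑collidine, CH2Cl2, −78 °C
Reagents that add atoms: acetyl chloride, CC(=O)Cl
Why: Chemoselective acylation: acetyl chloride with collidine at low temperature acylates a primary alcohol much faster than a secondary one, and here the C3 hydroxyl is axial and neopentyl and the C2 hydroxyl secondary, so only O15 should react.

**Compound list**

1 | 6‑methoxy‑3,4‑dihydronaphthalen‑2(1H)‑one (6‑methoxy‑2‑tetralone) | COc1ccc2CC(=O)CCc2c1 | starting material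
2 | iodomethane | CI | starting material
3 | 6‑methoxy‑1‑methyl‑3,4‑dihydronaphthalen‑2(1H)‑one (racemic) | COc1ccc2c(c1)CCC(=O)C2C | intermediate
4 | 6‑methoxy‑1,1‑dimethyl‑3,4‑dihydronaphthalen‑2(1H)‑one | COc1ccc2c(c1)CCC(=O)C2(C)C | intermediate
5 | (S)‑6‑methoxy‑1,1‑dimethyl‑1,2,3,4‑tetrahydronaphthalen‑2‑ol | COc1ccc2c(c1)CC[C@H](O)C2(C)C | intermediate
6 | (S)‑6‑methoxy‑1,1‑dimethyl‑1,2,3,4,5,8‑hexahydronaphthalen‑2‑ol | COC1=CCC2=C(C1)CC[C@H](O)C2(C)C | intermediate
7 | (S)‑6‑hydroxy‑5,5‑dimethyl‑3,4,5,6,7,8‑hexahydronaphthalen‑2(1H)‑one (C5=C10 alkene) | O=C1CCC2=C(C1)CC[C@H](O)C2(C)C | intermediate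
8 | (4aR,6S)‑6‑hydroxy‑5,5‑dimethyl‑4,4a,5,6,7,8‑hexahydronaphthalen‑2(3H)‑one (labdane 3S,5R; H‑5 trans to the hydroxyl) | C1=C2CC[C@H](O)C(C)(C)[C@@H]2CCC1=O | intermediate
9 | (4aR,6S)‑5,5‑dimethyl‑6‑(triethylsilyloxy)‑4,4a,5,6,7,8‑hexahydronaphthalen‑2(3H)‑one | C1=C2CC[C@H](O[Si](CC)(CC)CC)C(C)(C)[C@@H]2CCC1=O | intermediate
10 | but‑3‑yn‑1‑ol | C#CCCO | starting material
11 | (but‑3‑yn‑1‑yloxy)(tert‑butyl)dimethylsilane | C#CCCO[Si](C)(C)C(C)(C)C | intermediate
12 | (E)‑[4‑(tert‑butyldimethylsilyloxy)‑2‑methylbut‑1‑en‑1‑yl]dimethylalane | C[Al](C)/C=C(\C)CCO[Si](C)(C)C(C)(C)C | intermediate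
13 | lithium (E)‑butyl[4‑(tert‑butyldimethylsilyloxy)‑2‑methylbut‑1‑en‑1‑yl]dimethylaluminate | [Li+].CCCC[Al-](C)(C)/C=C(\C)CCO[Si](C)(C)C(C)(C)C | intermediate
14 | (E)‑5‑(tert‑butyldimethylsilyloxy)‑3‑methylpent‑2‑en‑1‑ol | OC/C=C(\C)CCO[Si](C)(C)C(C)(C)C | intermediate
15 | (E)‑1‑(tert‑butyldiphenylsilyloxy)‑5‑(tert‑butyldimethylsilyloxy)‑3‑methylpent‑2‑ene | CC(C)(C)[Si](c1ccccc1)(c1ccccc1)OC/C=C(\C)CCO[Si](C)(C)C(C)(C)C | intermediate
16 | (E)‑5‑(tert‑butyldiphenylsilyloxy)‑3‑methylpent‑3‑en‑1‑ol | CC(C)(C)[Si](c1ccccc1)(c1ccccc1)OC/C=C(\C)CCO | intermediate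
17 | (E)‑tert‑butyl[(5‑iodo‑3‑methylpent‑2‑en‑1‑yl)oxy]diphenylsilane | CC(C)(C)[Si](c1ccccc1)(c1ccccc1)OC/C=C(\C)CCI | intermediate
18 | methyllithium | [Li]C | starting material
19 | lithium dimethylcuprate | [Li+].C[Cu-]C | intermediate
20 | trimethyl{[(4aR,6S,8aR)‑5,5,8a‑trimethyl‑6‑(triethylsilyloxy)‑3,4,4a,5,6,7,8,8a‑octahydronaphthalen‑2‑yl]oxy}silane (labdane 3S,5R,10R; C20 cis to H‑5) | C1=C(O[Si](C)(C)C)CC[C@H]2C(C)(C)[C@@H](O[Si](CC)(CC)CC)CC[C@@]12C | intermediate
21 | lithium (4aR,6S,8aR)‑5,5,8a‑trimethyl‑6‑(triethylsilyloxy)‑3,4,4a,5,6,7,8,8a‑octahydronaphthalen‑2‑olate | C1=C([O-])CC[C@H]2C(C)(C)[C@@H](O[Si](CC)(CC)CC)CC[C@@]12C.[Li+] | intermediate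
22 | (3S,5R,9S,10R,13E)‑15‑(tert‑butyldiphenylsilyloxy)‑3‑(triethylsilyloxy)‑17‑norlabd‑13‑en‑8‑one (cis‑fused; C20, H‑5 and C9 chain α, 3‑O β) | CC(C)(C)[Si](c1ccccc1)(c1ccccc1)OC/C=C(\C)CC[C@@H]1C(=O)CC[C@H]2C(C)(C)[C@@H](O[Si](CC)(CC)CC)CC[C@@]12C | intermediate
23 | potassium C7=C8 enolate of 22 | CC(C)(C)[Si](c1ccccc1)(c1ccccc1)OC/C=C(\C)CC[C@@H]1C([O-])=CC[C@H]2C(C)(C)[C@@H](O[Si](CC)(CC)CC)CC[C@@]12C.[K+] | intermediate
24 | (3S,5R,9S,10R,13E)‑15‑(tert‑butyldiphenylsilyloxy)‑3‑(triethylsilyloxy)‑17‑norlabda‑7,13‑dien‑8‑yl trifluoromethanesulfonate | CC(C)(C)[Si](c1ccccc1)(c1ccccc1)OC/C=C(\C)CC[C@@H]1C(OS(=O)(=O)C(F)(F)F)=CC[C@H]2C(C)(C)[C@@H](O[Si](CC)(CC)CC)CC[C@@]12C | intermediate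
25 | (3S,5R,9R,10S,13E)‑15‑(tert‑butyldiphenylsilyloxy)‑3‑(triethylsilyloxy)labda‑7,13‑diene | CC(C)(C)[Si](c1ccccc1)(c1ccccc1)OC/C=C(\C)CC[C@@H]1C(C)=CC[C@H]2C(C)(C)[C@@H](O[Si](CC)(CC)CC)CC[C@@]12C | intermediate
26 | (3S,5R,9R,10S,13E)‑15‑(tert‑butyldiphenylsilyloxy)labda‑7,13‑dien‑3‑ol | CC(C)(C)[Si](c1ccccc1)(c1ccccc1)OC/C=C(\C)CC[C@@H]1C(C)=CC[C@H]2C(C)(C)[C@@H](O)CC[C@@]12C | intermediate
27 | (5R,9R,10S,13E)‑15‑(tert‑butyldiphenylsilyloxy)labda‑7,13‑dien‑3‑one | CC(C)(C)[Si](c1ccccc1)(c1ccccc1)OC/C=C(\C)CC[C@@H]1C(C)=CC[C@H]2C(C)(C)C(=O)CC[C@@]12C | intermediate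
28 | potassium C2=C3 enolate of 27 | CC(C)(C)[Si](c1ccccc1)(c1ccccc1)OC/C=C(\C)CC[C@@H]1C(C)=CC[C@H]2C(C)(C)C([O-])=CC[C@@]12C.[K+] | intermediate
29 | (2S,5R,9R,10S,13E)‑15‑(tert‑butyldiphenylsilyloxy)‑2‑hydroxylabda‑7,13‑dien‑3‑one (2β‑OH) | CC(C)(C)[Si](c1ccccc1)(c1ccccc1)OC/C=C(\C)CC[C@@H]1C(C)=CC[C@H]2C(C)(C)C(=O)[C@@H](O)C[C@@]12C | intermediate
30 | (2S,3R,5R,9R,10S,13E)‑15‑(tert‑butyldiphenylsilyloxy)labda‑7,13‑diene‑2,3‑diol (2β,3β) | CC(C)(C)[Si](c1ccccc1)(c1ccccc1)OC/C=C(\C)CC[C@@H]1C(C)=CC[C@H]2C(C)(C)[C@@H](O)[C@@H](O)C[C@@]12C | intermediate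
31 | (2S,3R,5R,9R,10S,13E)‑labda‑7,13‑diene‑2,3,15‑triol | OC/C=C(\C)CC[C@@H]1C(C)=CC[C@H]2C(C)(C)[C@@H](O)[C@@H](O)C[C@@]12C | intermediate
32 | (2S,3R,5R,9R,10S,13E)‑2,3‑dihydroxylabda‑7,13‑dien‑15‑yl acetate, i.e. (E)‑5‑[(1R,4aR,6R,7S,8aS)‑6,7‑dihydroxy‑2,5,5,8a‑tetramethyl‑1,4,4a,5,6,7,8,8a‑octahydronaphthalen‑1‑yl]‑3‑methylpent‑2‑en‑1‑yl acetate | CC(=O)OC/C=C(\C)CC[C@@H]1C(C)=CC[C@H]2C(C)(C)[C@@H](O)[C@@H](O)C[C@@]12C | target

**Step count and risks**

Total steps: 19. Longest linear sequence: 14 steps (steps 1–5, then 11–19); the iodide branch (steps 6–10) is 5 steps.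

Steps most likely to fail:

Step 11 (key step). The alkylation at the hindered C9 enolate carbon may be outrun by E2 elimination of the homoallylic iodide or by proton transfer and polyalkylation, and the face selectivity at C9 rests on conformational analysis. Fallback: the operation is split and the electrophile changed in kind. It sets out from 9 and 16: the conjugate addition is run as before and the silyl enol ether 20 is isolated. Alcohol 16 is converted with Tf2O and 2,6‑di‑tert‑butyl‑4‑methylpyridine at −78 °C into (E)‑5‑(tert‑butyldiphenylsilyloxy)‑3‑methylpent‑3‑en‑1‑yl trifluoromethanesulfonate F1. The lithium enolate 21, regenerated from 20 with MeLi, is then alkylated by this triflate at −78 °C in THF without HMPA; primary triflates alkylate hindered enolates at temperatures where elimination does not compete. The fallback comes back to the route at ketone 22.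

Step 16. The oxidant may approach the α face of the C2 enolate if ring A reacts through the other half‑chair, which would give the 2α‑hydroxy epimer. Fallback: a redox relay that uses the same conformational bias in the opposite sense. It sets out from 27, whose hydroxylation then gives (2R,5R,9R,10S,13E)‑15‑(tert‑butyldiphenylsilyloxy)‑2‑hydroxylabda‑7,13‑dien‑3‑one F2. NaBH4 reduces this by axial attack to the trans‑diequatorial (2R,3R,5R,9R,10S,13E)‑15‑(tert‑butyldiphenylsilyloxy)labda‑7,13‑diene‑2,3‑diol F3. The less hindered C2 carbinol is oxidised selectively (TEMPO, PhI(OAc)2, CH2Cl2; the neopentyl C3 carbinol reacts far more slowly) to (3R,5R,9R,10S,13E)‑15‑(tert‑butyldiphenylsilyloxy)‑3‑hydroxylabda‑7,13‑dien‑2‑one F4. NaBH4 then reduces the C2 ketone from the α face, because the β face is blocked by the same syn‑axial C9 and C4 β‑methyl that diverted the oxidant. The fallback comes back to the route at diol 30.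

Step 19. Acetylation may not stop at the primary hydroxyl, and esters of the C2 hydroxyl would then contaminate the product. Fallback: temporary protection of the diol. It sets out from 30, which with 2,2‑dimethoxypropane and PPTS gives the 2,3‑O‑isopropylidene derivative of 30 F5. TBAF releases the 2,3‑O‑isopropylidene derivative of triol 31 F6, and Ac2O/pyridine/DMAP gives the 2,3‑O‑isopropylidene derivative of the target F7. 80% aqueous acetic acid at rt then removes the acetonide without touching the allylic acetate, and the fallback arrives at target 32.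

**Further compounds**

F1 | step 11 | (E)‑5‑(tert‑butyldiphenylsilyloxy)‑3‑methylpent‑3‑en‑1‑yl trifluoromethanesulfonate | CC(C)(C)[Si](c1ccccc1)(c1ccccc1)OC/C=C(\C)CCOS(=O)(=O)C(F)(F)F
F2 | step 16 | (2R,5R,9R,10S,13E)‑15‑(tert‑butyldiphenylsilyloxy)‑2‑hydroxylabda‑7,13‑dien‑3‑one (2α‑hydroxy epimer of 29) | CC(C)(C)[Si](c1ccccc1)(c1ccccc1)OC/C=C(\C)CC[C@@H]1C(C)=CC[C@H]2C(C)(C)C(=O)[C@H](O)C[C@@]12C
F3 | step 16 | (2R,3R,5R,9R,10S,13E)‑15‑(tert‑butyldiphenylsilyloxy)labda‑7,13‑diene‑2,3‑diol (2α,3β) | CC(C)(C)[Si](c1ccccc1)(c1ccccc1)OC/C=C(\C)CC[C@@H]1C(C)=CC[C@H]2C(C)(C)[C@@H](O)[C@H](O)C[C@@]12C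
F4 | step 16 | (3R,5R,9R,10S,13E)‑15‑(tert‑butyldiphenylsilyloxy)‑3‑hydroxylabda‑7,13‑dien‑2‑one | CC(C)(C)[Si](c1ccccc1)(c1ccccc1)OC/C=C(\C)CC[C@@H]1C(C)=CC[C@H]2C(C)(C)[C@@H](O)C(=O)C[C@@]12C
F5 | step 19 | 2,3‑O‑isopropylidene derivative of 30 | CC(C)(C)[Si](c1ccccc1)(c1ccccc1)OC/C=C(\C)CC[C@@H]1C(C)=CC[C@H]2C(C)(C)[C@H]3OC(C)(C)O[C@H]3C[C@@]12C
F6 | step 19 | 2,3‑O‑isopropylidene derivative of 31 | OC/C=C(\C)CC[C@@H]1C(C)=CC[C@H]2C(C)(C)[C@H]3OC(C)(C)O[C@H]3C[C@@]12C
F7 | step 19 | 2,3‑O‑isopropylidene derivative of 32 | CC(=O)OC/C=C(\C)CC[C@@H]1C(C)=CC[C@H]2C(C)(C)[C@H]3OC(C)(C)O[C@H]3C[C@@]12C
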